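**Plan**

1. Retrosynthetic cuts, in order: the C8 ester; the C12 carbonyl oxygen (lactone back to a 3-methylenetetrahydrofuran); C7–C11 and C8–O together; the C6–O–C12 ether; the C7=C8 alkene; the furanone O–C3 bond; the C1–C2 bond.
2. Enabling feature (germacrane numbering: C1 ketone, C2=C3 furanone alkene with the O bridge C3–O–C10, C4 methyl, C6 lactone oxygen, C7 ring fusion, C8 acyloxy, C11–C13 methylene lactone): C6, C7 and C8 carry O, C and O in a row. A 2-haloallyl group on the C6 oxygen can therefore deliver C11 (already bearing C13) to C7 of a Z C7=C8 alkene through a five-membered ring and leave C8 as a radical for O2. The iodide is used so that halogen abstraction keeps pace with oxygen.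
3. Forward order: acetylide (C2) plus Weinreb amide (C1); gold-catalysed closure of the furanone ring; ring-closing metathesis at C7=C8 (ten-membered carbocycle, nine-membered oxacycle); radical closure of the methylenetetrahydrofuran; acylation; C12 oxidation to the lactone; acetonide removal.
4. Stereochemistry: C10 and the side-chain carbinol both come from (S)-lactic acid through its cis pivalaldehyde acetal (electrophile enters anti to tert-butyl). C6 comes from the D-glutamic-acid-derived lactone, C4 from trans methylation of that lactone, C7 from C6 and C8 from C7 in the key step.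

Key step: step 17

Assumption: lactone 6 is purchased; germacrane numbering is used for the ring compounds, and the C7 descriptor is 7R in 26 but 7S in 25 and 33–35 only because the CIP rank of C8 changes with its oxygen substituent, not because the centre changes.

**Route**

Step 1
Reactants: 1 (S)-lactic acid
Product: 2 (2S,5S)-2-tert-butyl-5-methyl-1,3-dioxolan-4-one
Conditions: t-BuCHO, TsOH (cat.), pentane, reflux with water separator; crystallisation from pentane at −78 °C
Reagents that add atoms: pivalaldehyde (CC(C)(C)C=O)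
Why: Acid-catalysed acetalisation of the α-hydroxy acid with azeotropic water removal is reversible, so the cis acetal (tert-butyl and methyl on the same face) should predominate and crystallise while the lactate stereocentre is untouched.

Step 2
Reactants: 2 (2S,5S)-2-tert-butyl-5-methyl-1,3-dioxolan-4-one
Product: 4 (2S,5R)-2-tert-butyl-5-methyl-5-(prop-2-en-1-yl)-1,3-dioxolan-4-one, via sodium enolate 3 (not isolated)
Conditions: NaN(SiMe3)2, THF, −78 °C; CH2=CHCH2Br, −78 → −40 °C
Reagents that add atoms: allyl bromide (C=CCBr)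
Why: Enolate C-alkylation with self-regeneration of the stereocentre: the acetal tert-butyl group shields one face of the planar enolate, so allyl bromide enters anti to it and the quaternary carbinol centre (later C10, R) forms with net retention, the more reactive sodium enolate being chosen so that the SN2 step is complete at low temperature before the thermally labile enolate can fragment.

Step 3
Reactants: 4 (2S,5R)-2-tert-butyl-5-methyl-5-(prop-2-en-1-yl)-1,3-dioxolan-4-one
Product: 5 (2R)-2-hydroxy-N-methoxy-N,2-dimethylpent-4-enamide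
Conditions: MeNH(OMe)·HCl, i-PrMgCl, THF, −20 → 0 °C; aq. NH4Cl
Reagents that add atoms: N,O-dimethylhydroxylamine hydrochloride (CNOC.Cl)
Why: Weinreb amide synthesis by attack of the chloromagnesium amide on the acylal carbonyl, which is more electrophilic than a simple ester; the hemiacetal alkoxide left behind sheds pivalaldehyde on work-up and the quaternary centre is not involved.

Step 4
Reactants: 6 (5R)-5-(hydroxymethyl)oxolan-2-one
Product: 7 (2R)-5-oxooxolane-2-carbaldehyde
Conditions: (COCl)2, DMSO, CH2Cl2, −78 °C; Et3N, −78 → −30 °C; filtered and used crude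
Reagents that add atoms: none
Why: Swern oxidation of the primary alcohol; the non-aqueous low-temperature protocol avoids hydration and epimerisation of the α-acyloxy aldehyde, which is used at once.

Step 5
Reactants: 7 (2R)-5-oxooxolane-2-carbaldehyde
Product: 8 (5R)-5-ethenyloxolan-2-one
Conditions: Ph3PCH3Br, KN(SiMe3)2, THF, 0 °C; ylide added to 7 at −78 → 0 °C
Reagents that add atoms: methyltriphenylphosphonium bromide (C[P+](c1ccccc1)(c1ccccc1)c1ccccc1.[Br-])
Why: Wittig methylenation; the aldehyde reacts with the non-stabilised ylide far faster than the lactone carbonyl at −78 °C, and adding the ylide to the aldehyde without excess base should preserve the C5 centre.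

Step 6
Reactants: 8 (5R)-5-ethenyloxolan-2-one
Product: 10 (3S,5R)-5-ethenyl-3-methyloxolan-2-one, via lithium enolate 9 (not isolated)
Conditions: LiN(i-Pr)2, THF, −78 °C; MeI, −78 °C
Reagents that add atoms: iodomethane (CI)
Why: Alkylation of the lactone lithium enolate; iodomethane approaches the face opposite the C5 vinyl group, which should favour the trans (3S,5R) lactone (future C4 and C6), the minor cis isomer being removed by chromatography.

Step 7
Reactants: 10 (3S,5R)-5-ethenyl-3-methyloxolan-2-one
Product: 11 (3S,5R)-5-ethenyl-3-methyloxolan-2-ol (anomers)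
Conditions: i-Bu2AlH, CH2Cl2, −78 °C; aq. potassium sodium tartrate
Reagents that add atoms: none
Why: Partial reduction of the lactone with one hydride equivalent; the aluminium hemiacetal is stable at −78 °C and gives the lactol on work-up without touching either stereocentre or the alkene.

Step 8
Reactants: 11 (3S,5R)-5-ethenyl-3-methyloxolan-2-ol
Product: 12 (3R,5S)-5-methylhept-1-en-6-yn-3-ol
Conditions: MeC(O)C(N2)P(O)(OMe)2, K2CO3, MeOH, 0 °C → rt
Reagents that add atoms: dimethyl (1-diazo-2-oxopropyl)phosphonate (COP(=O)(OC)C(=[N+]=[N-])C(C)=O)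
Why: Seyferth–Gilbert homologation in the Ohira–Bestmann variant acts on the open hydroxy-aldehyde tautomer of the lactol and turns CHO into C≡CH with loss of N2; the carbonate/methanol medium is mild enough that the α-methyl centre is expected to survive.

Step 9
Reactants: 12 (3R,5S)-5-methylhept-1-en-6-yn-3-ol
Product: 13 tert-butyldimethyl{[(3R,5S)-5-methylhept-1-en-6-yn-3-yl]oxy}silane
Conditions: t-BuMe2SiCl, imidazole, DMF, rt
Reagents that add atoms: tert-butyldimethylsilyl chloride (CC(C)(C)[Si](C)(C)Cl)
Why: Standard silylation of the secondary allylic alcohol; the silyl ether keeps the C6 oxygen from competing with the tertiary hydroxyl in the later alkyne hydroalkoxylation.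

Step 10
Reactants: 13 tert-butyldimethyl{[(3R,5S)-5-methylhept-1-en-6-yn-3-yl]oxy}silane; 5 (2R)-2-hydroxy-N-methoxy-N,2-dimethylpent-4-enamide
Product: 16 (4R,8S,10R)-10-[(tert-butyldimethylsilyl)oxy]-4-hydroxy-4,8-dimethyldodeca-1,11-dien-6-yn-5-one, via lithium acetylide 14 (not isolated), via chloromagnesium alkoxide 15 (not isolated)
Conditions: 13, n-BuLi, THF, −78 °C; 5, i-PrMgCl, THF, −20 °C; combined, −78 → 0 °C; aq. NH4Cl
Reagents that add atoms: none
Why: Acylation of a lithium acetylide by a Weinreb amide forms C1–C2; the chelated tetrahedral adduct prevents double addition, prior conversion of the tertiary hydroxyl into its magnesium alkoxide saves acetylide, and no stereocentre is touched.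

Step 11
Reactants: 16 (4R,8S,10R)-10-[(tert-butyldimethylsilyl)oxy]-4-hydroxy-4,8-dimethyldodeca-1,11-dien-6-yn-5-one
Product: 17 (2R)-5-[(2S,4R)-4-[(tert-butyldimethylsilyl)oxy]hex-5-en-2-yl]-2-methyl-2-(prop-2-en-1-yl)furan-3(2H)-one
Conditions: [(4-CF3C6H4)3P]AuCl (5 mol %), AgOSO2CF3 (5 mol %), toluene, rt
Reagents that add atoms: none
Why: Cationic monovalent gold activates the ynone alkyne for 5-endo-dig attack of the α'-hydroxyl and protodeauration gives the 3(2H)-furanone (O–C3 bond); the neutral conditions leave the C4 centre, the silyl ether and both terminal alkenes alone.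

Step 12
Reactants: 17 (2R)-5-[(2S,4R)-4-[(tert-butyldimethylsilyl)oxy]hex-5-en-2-yl]-2-methyl-2-(prop-2-en-1-yl)furan-3(2H)-one
Product: 18 (2S,4R,5Z,8R)-4-[(tert-butyldimethylsilyl)oxy]-2,8-dimethyl-11-oxabicyclo[6.2.1]undeca-1(10),5-dien-9-one
Conditions: second-generation Grubbs catalyst, (H2IMes)(PCy3)Cl2Ru=CHPh (10 mol %), CH2Cl2 (1 mM), 40 °C
Reagents that add atoms: none
Why: Ring-closing metathesis with loss of ethylene; the furanone holds the allyl and vinyl arms 1,3 across its oxygen and C10 is quaternary, which should favour closure of the nine-membered oxacycle over oligomerisation at high dilution, and the Z C7=C8 alkene is expected because the E isomer of a ring this size is much more strained.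

Step 13
Reactants: 18 (2S,4R,5Z,8R)-4-[(tert-butyldimethylsilyl)oxy]-2,8-dimethyl-11-oxabicyclo[6.2.1]undeca-1(10),5-dien-9-one
Product: 19 (2S,4R,5Z,8R)-4-hydroxy-2,8-dimethyl-11-oxabicyclo[6.2.1]undeca-1(10),5-dien-9-one
Conditions: HF·pyridine, pyridine, THF, 0 °C → rt
Reagents that add atoms: none
Why: Fluoride cleavage of the Si–O bond under buffered, weakly acidic conditions, chosen over basic fluoride so that the liberated C6 hydroxyl does not add to the furanone.

Step 14
Reactants: 20 prop-2-yn-1-ol
Product: 21 2-iodoprop-2-en-1-ol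
Conditions: NaI, Me3SiCl, H2O, MeCN, rt
Reagents that add atoms: sodium iodide ([Na+].[I-])
Why: Markovnikov hydroiodination of the terminal alkyne by HI generated in the flask gives the 2-iodoalkene regioselectively.

Step 15
Reactants: 21 2-iodoprop-2-en-1-ol
Product: 22 3-bromo-2-iodoprop-1-ene
Conditions: PBr3, Et2O, 0 °C
Reagents that add atoms: phosphorus tribromide (BrP(Br)Br)
Why: Conversion of the allylic alcohol into the bromide by displacement of its phosphite ester; the vinyl iodide is inert.

Step 16
Reactants: 19 (2S,4R,5Z,8R)-4-hydroxy-2,8-dimethyl-11-oxabicyclo[6.2.1]undeca-1(10),5-dien-9-one; 22 3-bromo-2-iodoprop-1-ene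
Product: 24 (2S,4R,5Z,8R)-4-[(2-iodoprop-2-en-1-yl)oxy]-2,8-dimethyl-11-oxabicyclo[6.2.1]undeca-1(10),5-dien-9-one, via sodium alkoxide 23 (not isolated)
Conditions: NaH, THF–DMF, 0 °C; then 22, 0 °C → rt
Reagents that add atoms: none
Why: Williamson etherification; the alkoxide displaces the allylic bromide far faster than it can add to the vinylogous ester, the vinyl iodide does not react, and C6 keeps its configuration because its C–O bond is not broken.

Step 17
Reactants: 24 (2S,4R,5Z,8R)-4-[(2-iodoprop-2-en-1-yl)oxy]-2,8-dimethyl-11-oxabicyclo[6.2.1]undeca-1(10),5-dien-9-one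
Product: 26 (4S,6R,7R,8S,10R)-8-hydroxy-3,10:6,12-diepoxygermacra-2,11(13)-dien-1-one, via C8 hydroperoxide 25 (not isolated)
Conditions: Bu3SnH (slow addition), Et3B (cat.), dry air, toluene (5 mM), 0 °C → rt; then PPh3, rt
Reagents that add atoms: dioxygen (O=O)
Why: Bu3Sn• (started by Et3B/air) abstracts iodine from 24, the sp2 radical at C11 adds to C7 of the Z C7=C8 alkene, the secondary C8 radical combines with O2, the peroxyl radical takes hydrogen from Bu3SnH, and PPh3 reduces hydroperoxide 25 to the alcohol. The closest known reaction type is the Ueno–Stork-type tin hydride cyclisation of β-halo and 2-haloallyl ethers run under air (oxygenative radical cyclisation). The one ring closed is the 3-methylenetetrahydrofuran C6–O–C12–C11–C7, formed in the 5-exo-trig mode. C7 is controlled by C6: allylic 1,3-strain in the Z alkene turns H6 into the alkene plane, so the tether on the C6 oxygen reaches C7 only from the face opposite C5 and H7 ends anti to H6 (trans fusion; 7R in 26, the same spatial arrangement as 7S in the target). C8 is expected to be set by oxygen capture anti to the new C7–C11 bond, on the face of the radical flanked by H7 and not by C11 and its methylene (8S). The step needs ring closure to outrun oxygen capture of the vinyl radical and oxygen capture to outrun reduction or ring expansion of the C8 radical; fast iodine abstraction, the three-atom ether tether, the low oxygen content of air-saturated toluene and slow addition of the stannane are chosen to secure this.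

Step 18
Reactants: 2 (2S,5S)-2-tert-butyl-5-methyl-1,3-dioxolan-4-one
Product: 28 (2S,5R)-2-tert-butyl-5-(hydroxymethyl)-5-methyl-1,3-dioxolan-4-one, via lithium enolate 27 (not isolated)
Conditions: LiN(i-Pr)2, THF, −78 °C; CH2O (gas, from cracked paraformaldehyde), −78 °C; AcOH
Reagents that add atoms: formaldehyde (C=O)
Why: Aldol addition of the lithium enolate of 2 to monomeric formaldehyde, again anti to the tert-butyl group, sets the tertiary carbinol centre of the side chain with the R configuration, lithium being kept for this step because the chelated lithium aldolate should resist retro-aldol cleavage until the cold acetic acid quench.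

Step 19
Reactants: 28 (2S,5R)-2-tert-butyl-5-(hydroxymethyl)-5-methyl-1,3-dioxolan-4-one
Product: 30 methyl (4R)-2,2,4-trimethyl-1,3-dioxolane-4-carboxylate, via diol methyl ester 29 (not isolated)
Conditions: HCl (cat.), MeOH, 50 °C; evaporation; Me2C(OMe)2, TsOH (cat.), acetone, rt
Reagents that add atoms: methanol (CO); 2,2-dimethoxypropane (COC(C)(C)OC)
Why: Acid-catalysed methanolysis opens the acylal to the diol methyl ester with loss of pivalaldehyde, and acetal exchange with 2,2-dimethoxypropane then closes the five-membered acetonide; the quaternary centre is not involved.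

Step 20
Reactants: 30 methyl (4R)-2,2,4-trimethyl-1,3-dioxolane-4-carboxylate
Product: 31 (4R)-2,2,4-trimethyl-1,3-dioxolane-4-carboxylic acid
Conditions: LiOH, THF–H2O, 0 °C → rt; then cold 1 M HCl to pH 3
Reagents that add atoms: lithium hydroxide ([Li+].[OH-])
Why: Saponification of the methyl ester; the acetonide is stable to base and should survive the brief cold acidification.

Step 21
Reactants: 26 (4S,6R,7R,8S,10R)-8-hydroxy-3,10:6,12-diepoxygermacra-2,11(13)-dien-1-one; 31 (4R)-2,2,4-trimethyl-1,3-dioxolane-4-carboxylic acid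
Product: 33 (4S,6R,7S,8S,10R)-1-oxo-3,10:6,12-diepoxygermacra-2,11(13)-dien-8-yl (4R)-2,2,4-trimethyl-1,3-dioxolane-4-carboxylate, via mixed anhydride 32 (not isolated)
Conditions: 31, 2,4,6-Cl3C6H2COCl, Et3N, THF, rt; then 26, DMAP, toluene, rt → 40 °C
Reagents that add atoms: none
Why: Yamaguchi esterification; DMAP attacks the mixed anhydride at the less hindered aliphatic carbonyl and the acylpyridinium transfers the α,α-disubstituted acyl group to the secondary C8 hydroxyl with retention at C8.

Step 22
Reactants: 33 (4S,6R,7S,8S,10R)-1-oxo-3,10:6,12-diepoxygermacra-2,11(13)-dien-8-yl (4R)-2,2,4-trimethyl-1,3-dioxolane-4-carboxylate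
Product: 34 (4S,6R,7S,8S,10R)-1-oxo-3,10-epoxygermacra-2,11(13)-dien-12,6-olid-8-yl (4R)-2,2,4-trimethyl-1,3-dioxolane-4-carboxylate
Conditions: CrO3, 3,5-dimethylpyrazole, CH2Cl2, −20 → 0 °C
Reagents that add atoms: chromium trioxide (O=[Cr](=O)=O)
Why: Allylic oxidation by hexavalent chromium; C12 is the only CH2 activated by both the exocyclic alkene and the ether oxygen, and oxidation of 3-methylenetetrahydrofurans to α-methylene-γ-butyrolactones is established, while the esters, the acetonide and the electron-poor furanone alkene are expected to survive.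

Step 23
Reactants: 34 (4S,6R,7S,8S,10R)-1-oxo-3,10-epoxygermacra-2,11(13)-dien-12,6-olid-8-yl (4R)-2,2,4-trimethyl-1,3-dioxolane-4-carboxylate
Product: 35 (4S,6R,7S,8S,10R)-8-[(2R)-2,3-dihydroxy-2-methylpropanoyloxy]-1-oxo-3,10-epoxygermacra-2,11(13)-dien-12,6-olide
Conditions: CF3CO2H–H2O (9:1), CH2Cl2, 0 °C
Reagents that add atoms: none
Why: Acid-catalysed acetal hydrolysis releases acetone and the 1,2-diol; the conditions are too mild to cleave the esters or to hydrate the methylene lactone.

**Compound list**

1 | (S)-lactic acid, (2S)-2-hydroxypropanoic acid | C[C@H](O)C(=O)O | starting material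
2 | (2S,5S)-2-tert-butyl-5-methyl-1,3-dioxolan-4-one (cis acetal) | C[C@@H]1O[C@H](C(C)(C)C)OC1=O | intermediate
3 | sodium enolate of 2, sodium (2S)-2-tert-butyl-5-methyl-1,3-dioxol-4-olate | CC1=C(O[Na])O[C@@H](C(C)(C)C)O1 | intermediate
4 | (2S,5R)-2-tert-butyl-5-methyl-5-(prop-2-en-1-yl)-1,3-dioxolan-4-one | C=CC[C@@]1(C)O[C@H](C(C)(C)C)OC1=O | intermediate
5 | (2R)-2-hydroxy-N-methoxy-N,2-dimethylpent-4-enamide | C=CC[C@@](C)(O)C(=O)N(C)OC | intermediate
6 | (5R)-5-(hydroxymethyl)oxolan-2-one | O=C1CC[C@H](CO)O1 | starting material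
7 | (2R)-5-oxooxolane-2-carbaldehyde | O=C1CC[C@H](C=O)O1 | intermediate
8 | (5R)-5-ethenyloxolan-2-one | O=C1CC[C@H](C=C)O1 | intermediate
9 | lithium enolate of 8, lithium (5R)-5-ethenyl-4,5-dihydrofuran-2-olate | [Li]OC1=CC[C@H](C=C)O1 | intermediate
10 | (3S,5R)-5-ethenyl-3-methyloxolan-2-one (trans) | C[C@H]1C[C@H](C=C)OC1=O | intermediate
11 | (3S,5R)-5-ethenyl-3-methyloxolan-2-ol (anomers) | C[C@H]1C[C@H](C=C)OC1O | intermediate
12 | (3R,5S)-5-methylhept-1-en-6-yn-3-ol | C[C@H](C#C)C[C@@H](O)C=C | intermediate
13 | tert-butyldimethyl{[(3R,5S)-5-methylhept-1-en-6-yn-3-yl]oxy}silane | C[C@H](C#C)C[C@@H](O[Si](C)(C)C(C)(C)C)C=C | intermediate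
14 | lithium acetylide of 13 | [Li]C#C[C@@H](C)C[C@@H](O[Si](C)(C)C(C)(C)C)C=C | intermediate
15 | chloromagnesium alkoxide of 5 | C=CC[C@@](C)(O[Mg]Cl)C(=O)N(C)OC | intermediate
16 | (4R,8S,10R)-10-[(tert-butyldimethylsilyl)oxy]-4-hydroxy-4,8-dimethyldodeca-1,11-dien-6-yn-5-one | C=CC[C@@](C)(O)C(=O)C#C[C@@H](C)C[C@@H](O[Si](C)(C)C(C)(C)C)C=C | intermediate
17 | (2R)-5-[(2S,4R)-4-[(tert-butyldimethylsilyl)oxy]hex-5-en-2-yl]-2-methyl-2-(prop-2-en-1-yl)furan-3(2H)-one | C=CC[C@@]1(C)OC(=CC1=O)[C@@H](C)C[C@@H](O[Si](C)(C)C(C)(C)C)C=C | intermediate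
18 | (2S,4R,5Z,8R)-4-[(tert-butyldimethylsilyl)oxy]-2,8-dimethyl-11-oxabicyclo[6.2.1]undeca-1(10),5-dien-9-one (C6 silyl ether, Z C7=C8) | CC(C)(C)[Si](C)(C)O[C@@H]1C[C@H](C)C2=CC(=O)[C@@](C)(C/C=C\1)O2 | intermediate
19 | (2S,4R,5Z,8R)-4-hydroxy-2,8-dimethyl-11-oxabicyclo[6.2.1]undeca-1(10),5-dien-9-one | O[C@@H]1C[C@H](C)C2=CC(=O)[C@@](C)(C/C=C\1)O2 | intermediate
20 | prop-2-yn-1-ol | C#CCO | starting material
21 | 2-iodoprop-2-en-1-ol | C=C(I)CO | intermediate
22 | 3-bromo-2-iodoprop-1-ene | C=C(I)CBr | intermediate
23 | sodium alkoxide of 19 | [Na]O[C@@H]1C[C@H](C)C2=CC(=O)[C@@](C)(C/C=C\1)O2 | intermediate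
24 | (2S,4R,5Z,8R)-4-[(2-iodoprop-2-en-1-yl)oxy]-2,8-dimethyl-11-oxabicyclo[6.2.1]undeca-1(10),5-dien-9-one (key-step precursor) | C=C(I)CO[C@@H]1C[C@H](C)C2=CC(=O)[C@@](C)(C/C=C\1)O2 | intermediate
25 | (4S,6R,7S,8S,10R)-8-hydroperoxy-3,10:6,12-diepoxygermacra-2,11(13)-dien-1-one | C=C1CO[C@@H]2C[C@H](C)C3=CC(=O)[C@@](C)(C[C@H](OO)[C@@H]12)O3 | intermediate
26 | (4S,6R,7R,8S,10R)-8-hydroxy-3,10:6,12-diepoxygermacra-2,11(13)-dien-1-one (key-step product) | C=C1CO[C@@H]2C[C@H](C)C3=CC(=O)[C@@](C)(C[C@H](O)[C@@H]12)O3 | intermediate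
27 | lithium enolate of 2, lithium (2S)-2-tert-butyl-5-methyl-1,3-dioxol-4-olate | CC1=C(O[Li])O[C@@H](C(C)(C)C)O1 | intermediate
28 | (2S,5R)-2-tert-butyl-5-(hydroxymethyl)-5-methyl-1,3-dioxolan-4-one | OC[C@@]1(C)O[C@H](C(C)(C)C)OC1=O | intermediate
29 | methyl (2R)-2,3-dihydroxy-2-methylpropanoate | COC(=O)[C@](C)(O)CO | intermediate
30 | methyl (4R)-2,2,4-trimethyl-1,3-dioxolane-4-carboxylate | COC(=O)[C@@]1(C)COC(C)(C)O1 | intermediate
31 | (4R)-2,2,4-trimethyl-1,3-dioxolane-4-carboxylic acid | OC(=O)[C@@]1(C)COC(C)(C)O1 | intermediate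
32 | (4R)-2,2,4-trimethyl-1,3-dioxolane-4-carboxylic 2,4,6-trichlorobenzoic anhydride | O=C(OC(=O)c1c(Cl)cc(Cl)cc1Cl)[C@@]1(C)COC(C)(C)O1 | intermediate
33 | (4S,6R,7S,8S,10R)-1-oxo-3,10:6,12-diepoxygermacra-2,11(13)-dien-8-yl (4R)-2,2,4-trimethyl-1,3-dioxolane-4-carboxylate | C=C1CO[C@@H]2C[C@H](C)C3=CC(=O)[C@@](C)(C[C@H](OC(=O)[C@@]4(C)COC(C)(C)O4)[C@@H]12)O3 | intermediate
34 | (4S,6R,7S,8S,10R)-1-oxo-3,10-epoxygermacra-2,11(13)-dien-12,6-olid-8-yl (4R)-2,2,4-trimethyl-1,3-dioxolane-4-carboxylate | C=C1C(=O)O[C@@H]2C[C@H](C)C3=CC(=O)[C@@](C)(C[C@H](OC(=O)[C@@]4(C)COC(C)(C)O4)[C@@H]12)O3 | intermediate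
35 | (4S,6R,7S,8S,10R)-8-[(2R)-2,3-dihydroxy-2-methylpropanoyloxy]-1-oxo-3,10-epoxygermacra-2,11(13)-dien-12,6-olide (CNP0263764.2) | C=C1C(=O)O[C@@H]2C[C@H](C)C3=CC(=O)[C@@](C)(C[C@H](OC(=O)[C@](C)(O)CO)[C@@H]12)O3 | target

**Step count**

Total: 23 steps. Longest linear sequence: 15 steps (from 6 through steps 4–13, 16, 17, 21–23).

**Steps most likely to fail**

Step 17. The chain may be hard to balance: air can oxidise the stannane faster than iodine is abstracted, the vinyl radical can be captured by oxygen before it closes the ring, and the facial selectivity of oxygen capture at C8 may be poor. The fallback delivers the oxygen atom with a persistent nitroxide instead of O2. Setting out from 24, Bu3SnH and TEMPO (added in portions) in benzene at 70 °C, a tin-hydride-initiated cyclisation with nitroxide capture known for sp2 radicals, should give (4S,6R,7S,8S,10R)-8-[(2,2,6,6-tetramethylpiperidin-1-yl)oxy]-3,10:6,12-diepoxygermacra-2,11(13)-dien-1-one F1 without peroxyl intermediates, and the bulkier trap should sharpen the preference for the face anti to C11. Reductive N–O cleavage with Zn in AcOH–THF–H2O then comes back to the route at 26.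

Step 12. Cross-metathesis oligomerisation may outrun closure of the strained, oxygen-bridged nine-membered ring, and the catalyst may stall at the vinyl group next to the silyl ether. The fallback reverses the order of ring formation. Setting out from 16, ring-closing metathesis (second-generation Grubbs catalyst, (H2IMes)(PCy3)Cl2Ru=CHPh, high dilution) would first close the unbridged ten-membered carbocycle, (4S,6R,7Z,10R)-6-[(tert-butyldimethylsilyl)oxy]-10-hydroxy-4,10-dimethylcyclodec-7-en-2-yn-1-one F2; the internal, carbonyl-conjugated alkyne, flanked by a branched and a quaternary carbon, should be a poor metathesis partner. Transannular 5-endo-dig hydroalkoxylation with the cationic monovalent gold catalyst of step 11 then forms the furanone and comes back to the route at 18.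

Step 22. Conversion may be slow, and oxidation may go astray at the tertiary allylic C7–H or continue beyond the lactone. The fallback splits the oxidation into two milder operations. Setting out from 33, SeO2 (cat.) with t-BuOOH in CH2Cl2 should hydroxylate the allylic ether methylene to the lactol (4S,6R,7S,8S,10R)-12-hydroxy-1-oxo-3,10:6,12-diepoxygermacra-2,11(13)-dien-8-yl (4R)-2,2,4-trimethyl-1,3-dioxolane-4-carboxylate F3 (C12 epimers). MnO2 in CH2Cl2 then oxidises the allylic lactol and comes back to the route at 34.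

**Further compounds**

F1 | step 17 | (4S,6R,7S,8S,10R)-8-[(2,2,6,6-tetramethylpiperidin-1-yl)oxy]-3,10:6,12-diepoxygermacra-2,11(13)-dien-1-one | C=C1CO[C@@H]2C[C@H](C)C3=CC(=O)[C@@](C)(C[C@H](ON4C(C)(C)CCCC4(C)C)[C@@H]12)O3
F2 | step 12 | (4S,6R,7Z,10R)-6-[(tert-butyldimethylsilyl)oxy]-10-hydroxy-4,10-dimethylcyclodec-7-en-2-yn-1-one | C[C@H]1C[C@@H](O[Si](C)(C)C(C)(C)C)/C=C\C[C@@](C)(O)C(=O)C#C1
F3 | step 22 | (4S,6R,7S,8S,10R)-12-hydroxy-1-oxo-3,10:6,12-diepoxygermacra-2,11(13)-dien-8-yl (4R)-2,2,4-trimethyl-1,3-dioxolane-4-carboxylate | C=C1C(O)O[C@@H]2C[C@H](C)C3=CC(=O)[C@@](C)(C[C@H](OC(=O)[C@@]4(C)COC(C)(C)O4)[C@@H]12)O3
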